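## Analysis of the target

The target is an achiral isoflavone, 7-hydroxy-3-(5-hydroxy-8-methoxy-2,2-dimethyl-2H-chromen-6-yl)-4H-chromen-4-one. Ring A (C4a, C5–C8, C8a, hydroxyl on C7) is fused to γ-pyranone ring C (O1, C2, C3, C4). C3 carries ring B (C1'–C6'), which is fused across C3'–C4' to a 2,2-dimethyl-2H-pyran, ring D (O1'' on C4', C2''Me2, C3''=C4'' with C4'' on C3'). There is no stereocentre, so only constitution and substitution pattern have to be controlled. Ring B is pentasubstituted: C1' (bond to C3), C2' (free OH), C3' (ring D carbon), C4' (ring D oxygen), C5' (OMe), and only C6' carries hydrogen.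

The feature the route is built on is that the C2' hydroxyl and the C5' methoxy group are para to each other. Ring B is therefore a hydroquinone monomethyl ether, the reduced form of a para-quinone monoketal. The carbon ortho to its free hydroxyl, C1', is the one bonded to C3.

Sensitive groups are the styrene-type C3''=C4'' alkene of ring D (acid, electrophilic oxidants, hydrogenation), the very electron-rich and easily oxidised ring B, and C2 of the pyranone (opened by nucleophiles and base). The difficulty lies in three places: the congested C3–C1' bond next to a free ortho hydroxyl, the annulation of ring D at C3' between two oxygens with closure on O4' and not O2', and the four oxygen functions in three different states, which invite a long protecting-group sequence.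

## Retrosynthetic reasoning

Ring B and ring D atoms carry the target numbering (primed) in every compound, including the chromene fragments 5, 6 and 7.

**13 to 12.** Only the acetal O–C bond on the C7 oxygen is cut. The ring A hydroxyl is masked because the amide acetal used to make the enaminone would otherwise methylate it. The acetal is chosen because partial loss during the key step is harmless: both forms converge on 13.

**12 to 7 and 10 (key disconnection).** Two bonds are cut, C3–C1' and O1–C2, so ring C is opened and the two halves are separated in one move. Cutting here exploits the para C2'–OH/C5'–OMe pair. At the quinone monoketal oxidation level (7), C1' is an electrophilic carbon, and the α-carbon of the ortho-hydroxyaryl enaminone 10 is the matching nucleophile. The forward reaction has to join C3 to C1', rearomatise ring B and close the pyranone with loss of the amine. It delivers the free 2'-hydroxyl (from the ketone) and the 5'-methoxy group (from the ketal) with no halogen, no boron and no protecting group on ring B.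

**7 to 6.** The C5'–O ketal bond is cut. The forward step is an oxidative ketalisation of the para-methoxyphenol, raising ring B to the quinone level while leaving ring D intact.

**6 to 4 (through 5).** The C3'–C4'' bond of ring D is cut, leading back to an aryl 1,1-dimethylpropargyl ether. The methoxy group on C5' blocks the other ortho position, so the aromatic Claisen rearrangement can only go to C3'. The second ring B oxygen is carried as an acetate, so only the ether oxygen (O4') can close the pyran; this settles the O4'/O2' question.

**4 to 3.** The aryl C–O bond at C2' is traced back to an aryl–acetyl C–C bond (peracid oxygen insertion). This allows a start from an acetophenone in which the ring B oxygens are already differentiated as one OMe and one OH.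

**3 to 1 and 2.** The O4'–C2'' ether bond is cut, giving phenol 1 and tertiary propargylic chloride 2, which brings in all five carbons of ring D.

**10 to 9 to 8.** The enaminone C=C bond is cut (condensation of the methyl ketone with an amide acetal), then the acetal on the 4-hydroxyl of the acetophenone.

## Alternatives that were turned down

**Alternative 1:** the textbook route, cutting C3–C1' alone. The forward key step is a Suzuki–Miyaura coupling of 3-iodo-7-(methoxymethoxy)chromone A1 with the ring B pinacol boronate A2, giving bis-acetal A3, followed by deprotection. It was turned down because A2 needs protection of the 2'-hydroxyl and a directed metalation and borylation of an electron-rich chromene. A2 is also an ortho-alkoxy, electron-rich boronate and prone to protodeboronation. Ring C and the C3–C1' bond are made in separate steps, and both partners are prefunctionalised. It is kept as the fallback for the key step.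

**Alternative 2:** the deoxybenzoin route, cutting C4–C4a and then inserting C2. Friedel–Crafts (or Hoesch) acylation of a simple ring A diphenol with arylacetic acid A4 would give deoxybenzoin A5, which is closed with a one-carbon electrophile. It was turned down because the acylation needs a strong Lewis acid (BF3·OEt2 or ZnCl2/HCl) at elevated temperature, which the ring D alkene and an acetal on O2' would not survive. Postponing ring D reopens the O4'/O2' regiochemistry problem. A4 itself needs a multi-step one-carbon homologation of a ring B aldehyde.

**Alternative 3:** the biomimetic 2,3-aryl shift. Claisen–Schmidt condensation gives chalcone A6 and cyclisation gives flavanone A7, in which ring B is bonded to C2. Oxidation with Tl(NO3)3 or PhI(OH)OTs would move ring B from C2 to C3 and give A3. This changes the skeleton and copies the biosynthesis. It was turned down because the electrophilic oxidant (trivalent thallium or trivalent iodine) also attacks the ring D alkene, which undergoes oxidative ring contraction with the same reagents. The hydroquinone-type ring B that must migrate is also over-oxidised to a quinone. Ring D would have to be built after the shift on a ring B with differentiated protecting groups, which costs more steps than the shift wins.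

Key step: step 7

## Route

Remark: the target has no stereocentre, so the only stereodescriptors are the alkene geometries of the enaminones; compounds 1, 2 and 8 are taken as commercial.

Step 1
Reactants: 1 1-(3-hydroxy-4-methoxyphenyl)ethan-1-one; 2 3-chloro-3-methylbut-1-yne
Product: 3 1-{4-methoxy-3-[(2-methylbut-3-yn-2-yl)oxy]phenyl}ethan-1-one
Conditions: DBU, CuCl2·2H2O (cat.), MeCN, 0 °C to rt
Reagents that add atoms: none
Why: Copper-catalysed propargylic substitution of the tertiary chloride by the phenoxide (through a copper acetylide); it should give the hindered tertiary aryl ether without elimination to the enyne.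

Step 2
Reactants: 3 1-{4-methoxy-3-[(2-methylbut-3-yn-2-yl)oxy]phenyl}ethan-1-one
Product: 4 4-methoxy-3-[(2-methylbut-3-yn-2-yl)oxy]phenyl acetate
Conditions: mCPBA, CH2Cl2, 40 °C
Reagents that add atoms: meta-chloroperoxybenzoic acid, OOC(=O)c1cccc(Cl)c1
Why: Baeyer–Villiger oxidation; the electron-rich aryl group (para-methoxy) migrates in preference to methyl and gives the aryl acetate, and a terminal alkyne is inert to the peracid.

Step 3
Reactants: 4 4-methoxy-3-[(2-methylbut-3-yn-2-yl)oxy]phenyl acetate
Product: 6 8-methoxy-2,2-dimethyl-2H-chromen-5-ol, via 8-methoxy-2,2-dimethyl-2H-chromen-5-yl acetate 5 (not isolated)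
Conditions: o-xylene, 140 °C; then K2CO3 (cat.), MeOH, rt, under argon
Reagents that add atoms: none
Why: Aromatic propargyl Claisen rearrangement: the 3,3-shift can only go to C3' because C5' bears the methoxy group, and enolisation, 1,5-hydrogen shift and oxa-6π electrocyclisation close ring D on the ether oxygen. The acetate keeps the second oxygen from competing, and methanolysis then frees the phenol.

Step 4
Reactants: 6 8-methoxy-2,2-dimethyl-2H-chromen-5-ol
Product: 7 8,8-dimethoxy-2,2-dimethyl-2H-chromen-5(8H)-one
Conditions: PhI(OAc)2, MeOH, 0 °C
Reagents that add atoms: methanol, CO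
Why: Oxidative dearomatisation of a para-methoxyphenol by trivalent iodine: two-electron oxidation and capture of the cation by methanol at the methoxy-bearing para carbon should give the quinone monoketal. The phenol is oxidised much faster than the ring D alkene at 0 °C.

Step 5
Reactants: 8 1-(2,4-dihydroxyphenyl)ethan-1-one
Product: 9 1-[2-hydroxy-4-(methoxymethoxy)phenyl]ethan-1-one
Conditions: MOMCl, K2CO3, acetone, rt
Reagents that add atoms: chloromethyl methyl ether, COCCl
Why: Williamson-type O-alkylation; the 2-hydroxyl is tied up in a hydrogen bond to the ketone, so only the 4-hydroxyl should be acetalised.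

Step 6
Reactants: 9 1-[2-hydroxy-4-(methoxymethoxy)phenyl]ethan-1-one
Product: 10 (E)-3-(dimethylamino)-1-[2-hydroxy-4-(methoxymethoxy)phenyl]prop-2-en-1-one
Conditions: Me2NCH(OMe)2, toluene, 90 °C
Reagents that add atoms: N,N-dimethylformamide dimethyl acetal, COC(OC)N(C)C
Why: Condensation of the methyl ketone with the amide acetal (enaminone formation); the chelated 2-hydroxyl stays free and the thermodynamic E isomer should form.

Step 7
Reactants: 7 8,8-dimethoxy-2,2-dimethyl-2H-chromen-5(8H)-one; 10 (E)-3-(dimethylamino)-1-[2-hydroxy-4-(methoxymethoxy)phenyl]prop-2-en-1-one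
Product: 12 3-(5-hydroxy-8-methoxy-2,2-dimethyl-2H-chromen-6-yl)-7-(methoxymethoxy)-4H-chromen-4-one, via α-aryl enaminone 11 (not isolated)
Conditions: CF3CO2H (slow addition), (CF3)2CHOH, 0 °C to rt
Reagents that add atoms: none
Why: Proposed new method: the acid in (CF3)2CHOH should ionise the ketal of 7 (loss of methanol) to an O-methyl oxocarbenium ion, the two-electron-oxidised form of ring B, whose charge is shared by C1'; the nucleophilic α-carbon of enaminone 10 attacks C1' and forms the C3–C1' bond, and loss of two protons rearomatises ring B and gives α-aryl enaminone 11. The hydrogen-bonded ring A hydroxyl of 11 then adds to the protonated enaminone carbon (6-endo-trig oxa-Michael addition, the same as a 6-exo-trig attack on the iminium tautomer) and dimethylamine is expelled, which closes pyranone ring C. The closest known reaction types are the acid-promoted SN2'-type coupling of quinone monoketals with arenes and alkenes at the carbon α to the carbonyl, the Nenitzescu addition of enaminones to quinones, and the tandem α-functionalisation/chromone annulation of ortho-hydroxyaryl enaminones with halogen, chalcogen and aryliodonium electrophiles; what is new is the use of a quinone monoketal as the electrophile of such an annulation. No stereocentre is formed, so no element of stereocontrol is needed. Site selectivity on the electrophile is needed for C1' over C3', C6' and the vinylogous carbon C3'' of ring D: C3' is fully substituted and made electron-rich by the ring D oxygen, C6' is reached only by a Michael pathway that the ionising medium suppresses, and C3'' is shielded by the two methyl groups on C2''. Chemoselectivity of the ring closure is needed for the ring A hydroxyl (pyranone) over the newly formed ring B hydroxyl (benzofuran, the Nenitzescu mode): the ring A phenol is held beside the enaminone carbon by its hydrogen bond to the carbonyl and leads to the conjugated γ-pyranone, which is the closure that α-aryl enaminones bearing a free ortho-hydroxyl on the aryl group undergo in the deoxybenzoin route to 2'-hydroxyisoflavones, and the reversible aminal formation lets the more stable pyranone drain the equilibrium. Slow addition of the acid at 0 °C and a small excess of 10 keep the enaminone from closing to the 3-unsubstituted chromone before it is arylated and leave no oxidant behind. The ketal carbonyl becomes the free 2'-hydroxyl and one ketal methoxy group becomes the 5'-methoxy group, so ring B needs no protecting group.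

Step 8
Reactants: 12 3-(5-hydroxy-8-methoxy-2,2-dimethyl-2H-chromen-6-yl)-7-(methoxymethoxy)-4H-chromen-4-one
Product: 13 7-hydroxy-3-(5-hydroxy-8-methoxy-2,2-dimethyl-2H-chromen-6-yl)-4H-chromen-4-one
Conditions: HCl (aq.), MeOH, 50 °C
Reagents that add atoms: none
Why: Acid-catalysed transacetalisation of the aryl methoxymethyl ether to methanol; these are the usual conditions for pyrano-isoflavones and should leave the methyl ether, the pyranone and, at moderate temperature, the ring D alkene untouched.

## Compound list

1 | 1-(3-hydroxy-4-methoxyphenyl)ethan-1-one | CC(=O)c1ccc(OC)c(O)c1 | starting material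
2 | 3-chloro-3-methylbut-1-yne | CC(C)(Cl)C#C | starting material
3 | 1-{4-methoxy-3-[(2-methylbut-3-yn-2-yl)oxy]phenyl}ethan-1-one | CC(=O)c1ccc(OC)c(OC(C)(C)C#C)c1 | intermediate
4 | 4-methoxy-3-[(2-methylbut-3-yn-2-yl)oxy]phenyl acetate | CC(=O)Oc1ccc(OC)c(OC(C)(C)C#C)c1 | intermediate
5 | 8-methoxy-2,2-dimethyl-2H-chromen-5-yl acetate | CC(=O)Oc1ccc(OC)c2OC(C)(C)C=Cc12 | intermediate
6 | 8-methoxy-2,2-dimethyl-2H-chromen-5-ol | COc1ccc(O)c2c1OC(C)(C)C=C2 | intermediate
7 | 8,8-dimethoxy-2,2-dimethyl-2H-chromen-5(8H)-one | COC1(OC)C=CC(=O)C2=C1OC(C)(C)C=C2 | intermediate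
8 | 1-(2,4-dihydroxyphenyl)ethan-1-one | CC(=O)c1ccc(O)cc1O | starting material
9 | 1-[2-hydroxy-4-(methoxymethoxy)phenyl]ethan-1-one | CC(=O)c1ccc(OCOC)cc1O | intermediate
10 | (E)-3-(dimethylamino)-1-[2-hydroxy-4-(methoxymethoxy)phenyl]prop-2-en-1-one | CN(C)/C=C/C(=O)c1ccc(OCOC)cc1O | intermediate
11 | (E)-3-(dimethylamino)-2-(5-hydroxy-8-methoxy-2,2-dimethyl-2H-chromen-6-yl)-1-[2-hydroxy-4-(methoxymethoxy)phenyl]prop-2-en-1-one (either alkene isomer cyclises) | CN(C)/C=C(/C(=O)c1ccc(OCOC)cc1O)c1cc(OC)c2OC(C)(C)C=Cc2c1O | intermediate
12 | 3-(5-hydroxy-8-methoxy-2,2-dimethyl-2H-chromen-6-yl)-7-(methoxymethoxy)-4H-chromen-4-one | COCOc1ccc2c(c1)occ(-c1cc(OC)c3OC(C)(C)C=Cc3c1O)c2=O | intermediate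
13 | 7-hydroxy-3-(5-hydroxy-8-methoxy-2,2-dimethyl-2H-chromen-6-yl)-4H-chromen-4-one | COc1cc(-c2coc3cc(O)ccc3c2=O)c(O)c2c1OC(C)(C)C=C2 | target

## Step count and risk

Total step count: 8. Longest linear sequence: 6 (steps 1, 2, 3, 4, 7, 8); steps 5 and 6 form the two-step branch to 10.

**Step 7 (key step, proposed new method).** The most likely failure is loss of chemoselectivity in the ring closure: the new ring B hydroxyl may capture the iminium carbon faster than the ring A hydroxyl and divert the material to a 3-aroylbenzofuran. Two further risks are acid-mediated closure of 10 to the unsubstituted chromone before arylation, and attack of the cation through its vinylogous ring D position.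

Fallback (known chemistry; sets out from 6 and 10, returns at 13): 10 is closed with I2 in CH2Cl2 to 3-iodo-7-(methoxymethoxy)-4H-chromen-4-one F1. Phenol 6 is protected with MOMCl/i-Pr2NEt as 8-methoxy-5-(methoxymethoxy)-2,2-dimethyl-2H-chromene F2. F2 is lithiated ortho to the acetal (n-BuLi, TMEDA, THF, −78 to 0 °C) and quenched with i-PrOBpin to give 2-[8-methoxy-5-(methoxymethoxy)-2,2-dimethyl-2H-chromen-6-yl]-4,4,5,5-tetramethyl-1,3,2-dioxaborolane F3. Suzuki–Miyaura coupling of F1 with F3 (Pd(PPh3)4, a zerovalent palladium catalyst, K2CO3, dioxane/H2O, 80 °C) gives 7-(methoxymethoxy)-3-[8-methoxy-5-(methoxymethoxy)-2,2-dimethyl-2H-chromen-6-yl]-4H-chromen-4-one F4. The conditions of step 8 then remove both acetals and give 13.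

**Step 2.** Aryl migration in the Baeyer–Villiger oxidation of an aryl methyl ketone is slow, and the longer heating with a carboxylic acid present may cleave the tertiary propargylic ether.

Fallback (sets out from 2, returns at 4): commercial 3-hydroxy-4-methoxybenzaldehyde F5 is etherified with 2 under the conditions of step 1 to 4-methoxy-3-[(2-methylbut-3-yn-2-yl)oxy]benzaldehyde F6. The aldehyde is oxidised by mCPBA at rt much faster than a methyl ketone and gives 4-methoxy-3-[(2-methylbut-3-yn-2-yl)oxy]phenyl formate F7. K2CO3/MeOH frees 4-methoxy-3-[(2-methylbut-3-yn-2-yl)oxy]phenol F8, and Ac2O/pyridine gives 4.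

**Step 3.** The 3,3-shift into the position flanked by two oxygen substituents may be slow, so that attack at the methoxy-bearing carbon and thermal decomposition compete.

Fallback (sets out from 4, returns at 5; no new compound, F0): ring D is closed by a Friedel–Crafts-type 6-endo-dig hydroarylation of the alkyne with a cationic monovalent gold catalyst (Ph3PAuNTf2, CH2Cl2, rt) instead of a sigmatropic shift, followed by the same methanolysis to 6.

**Step 8.** Protonation of the ring D alkene gives a benzylic cation stabilised by two ortho oxygens, which may lead to solvent addition or oligomerisation during the acidic acetal cleavage.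

Fallback (sets out from 8 and 7, returns at 13): 8 is silylated at the 4-hydroxyl (i-Pr3SiCl, imidazole, DMF) to 1-{2-hydroxy-4-[(triisopropylsilyl)oxy]phenyl}ethan-1-one F9. Condensation with the amide acetal gives (E)-3-(dimethylamino)-1-{2-hydroxy-4-[(triisopropylsilyl)oxy]phenyl}prop-2-en-1-one F10. Coupling with 7 as in step 7 gives 3-(5-hydroxy-8-methoxy-2,2-dimethyl-2H-chromen-6-yl)-7-[(triisopropylsilyl)oxy]-4H-chromen-4-one F11. Bu4NF/AcOH in THF at 0 °C then removes the silyl group and gives 13 without acid treatment.

## Further compounds

F1 | step 7 | 3-iodo-7-(methoxymethoxy)-4H-chromen-4-one | COCOc1ccc2c(c1)occ(I)c2=O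
F2 | step 7 | 8-methoxy-5-(methoxymethoxy)-2,2-dimethyl-2H-chromene | COCOc1ccc(OC)c2OC(C)(C)C=Cc12
F3 | step 7 | 2-[8-methoxy-5-(methoxymethoxy)-2,2-dimethyl-2H-chromen-6-yl]-4,4,5,5-tetramethyl-1,3,2-dioxaborolane | COCOc1c(B2OC(C)(C)C(C)(C)O2)cc(OC)c2OC(C)(C)C=Cc12
F4 | step 7 | 7-(methoxymethoxy)-3-[8-methoxy-5-(methoxymethoxy)-2,2-dimethyl-2H-chromen-6-yl]-4H-chromen-4-one | COCOc1ccc2c(c1)occ(-c1cc(OC)c3OC(C)(C)C=Cc3c1OCOC)c2=O
F5 | step 2 | 3-hydroxy-4-methoxybenzaldehyde | COc1ccc(C=O)cc1O
F6 | step 2 | 4-methoxy-3-[(2-methylbut-3-yn-2-yl)oxy]benzaldehyde | COc1ccc(C=O)cc1OC(C)(C)C#C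
F7 | step 2 | 4-methoxy-3-[(2-methylbut-3-yn-2-yl)oxy]phenyl formate | COc1ccc(OC=O)cc1OC(C)(C)C#C
F8 | step 2 | 4-methoxy-3-[(2-methylbut-3-yn-2-yl)oxy]phenol | COc1ccc(O)cc1OC(C)(C)C#C
F0 | step 3 | none | none
F9 | step 8 | 1-{2-hydroxy-4-[(triisopropylsilyl)oxy]phenyl}ethan-1-one | CC(=O)c1ccc(O[Si](C(C)C)(C(C)C)C(C)C)cc1O
F10 | step 8 | (E)-3-(dimethylamino)-1-{2-hydroxy-4-[(triisopropylsilyl)oxy]phenyl}prop-2-en-1-one | CN(C)/C=C/C(=O)c1ccc(O[Si](C(C)C)(C(C)C)C(C)C)cc1O
F11 | step 8 | 3-(5-hydroxy-8-methoxy-2,2-dimethyl-2H-chromen-6-yl)-7-[(triisopropylsilyl)oxy]-4H-chromen-4-one | COc1cc(-c2coc3cc(O[Si](C(C)C)(C(C)C)C(C)C)ccc3c2=O)c(O)c2c1OC(C)(C)C=C2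
A1 | alternative 1 | 3-iodo-7-(methoxymethoxy)-4H-chromen-4-one | COCOc1ccc2c(c1)occ(I)c2=O
A2 | alternative 1 | 2-[8-methoxy-5-(methoxymethoxy)-2,2-dimethyl-2H-chromen-6-yl]-4,4,5,5-tetramethyl-1,3,2-dioxaborolane | COCOc1c(B2OC(C)(C)C(C)(C)O2)cc(OC)c2OC(C)(C)C=Cc12
A3 | alternative 1 | 7-(methoxymethoxy)-3-[8-methoxy-5-(methoxymethoxy)-2,2-dimethyl-2H-chromen-6-yl]-4H-chromen-4-one | COCOc1ccc2c(c1)occ(-c1cc(OC)c3OC(C)(C)C=Cc3c1OCOC)c2=O
A4 | alternative 2 | 2-[8-methoxy-5-(methoxymethoxy)-2,2-dimethyl-2H-chromen-6-yl]acetic acid | COCOc1c(CC(=O)O)cc(OC)c2OC(C)(C)C=Cc12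
A5 | alternative 2 | 1-(2,4-dihydroxyphenyl)-2-(5-hydroxy-8-methoxy-2,2-dimethyl-2H-chromen-6-yl)ethan-1-one | O=C(Cc1cc(OC)c2OC(C)(C)C=Cc2c1O)c1ccc(O)cc1O
A6 | alternative 3 | (E)-1-[2-hydroxy-4-(methoxymethoxy)phenyl]-3-[8-methoxy-5-(methoxymethoxy)-2,2-dimethyl-2H-chromen-6-yl]prop-2-en-1-one | COCOc1ccc(C(=O)/C=C/c2cc(OC)c3OC(C)(C)C=Cc3c2OCOC)c(O)c1
A7 | alternative 3 | racemic 7-(methoxymethoxy)-2-[8-methoxy-5-(methoxymethoxy)-2,2-dimethyl-2H-chromen-6-yl]chroman-4-one | COCOc1ccc2C(=O)CC(Oc2c1)c1cc(OC)c2OC(C)(C)C=Cc2c1OCOC
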